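**Plan**

1. Retrosynthesis: the ring bond C3=C4 of the 3-methylfuran-2(5H)-one is cut first (ring-closing metathesis of a (Z)-dienyl methacrylate), then the enol-ester O–C(=O) bond (back to a vinyl ketone), then the C–CH3 bond at the stereocentre (conjugate addition to an enethioate), then two allylic C(sp3)–C(sp3) bonds of the chain (down to 3-furylmethyl, geranyl chloride and a three-carbon acetal).
2. Enabling feature: in the ring O1–C2(=O)–C3(CH3)=C4H–C5(=CH–R), C5 is at ketone level. O1–C5=CH–R is therefore the (Z)-enol ester of a vinyl ketone and C2–C3 is a methacrylate, so C3 and C4 are the inner carbons of two terminal alkenes.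
3. Forward order: the furan is present from the start and the chain grows away from it (furylmethyl + geranyl, oxidation of the terminal (E)-methyl, three-carbon arm, two-carbon Wittig, methyl addition, vinyl ketone). The furanone is the only ring made and is closed last.
4. Stereochemistry: the (S)-centre comes from a copper/Josiphos-controlled addition of MeMgBr. The two (E)-alkenes come from geranyl chloride and the (E)-selective SeO2 oxidation. The (Z)-exocyclic alkene comes from the (Z)-dienolate geometry, which the metathesis does not touch.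

Key step: step 12

Assumption: in step 8 the (S,RFe)-Josiphos ligand is assumed to deliver methyl to the Si face of C3 of a linear (E)-enethioate; both ligand enantiomers are commercial, so the antipode would be used if a model reaction showed the opposite sense.

**Step 1**
Reactants: 1 furan-3-ylmethanol
Product: 2 3-(chloromethyl)furan
Conditions: SOCl2 (1.1 equiv), pyridine (1.2 equiv), Et2O, 0 °C; used promptly
Reagents that add atoms: thionyl chloride, O=S(Cl)Cl
Why: Chlorodehydroxylation of a primary alcohol through its chlorosulfite (Darzens halogenation) should proceed cleanly, with pyridine buffering HCl so that the furan survives.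

**Step 2**
Reactants: 2 3-(chloromethyl)furan; 3 geranyl chloride [(2E)-1-chloro-3,7-dimethylocta-2,6-diene]
Product: 5 dendrolasin [3-((3E)-4,8-dimethylnona-3,7-dien-1-yl)furan], via furan-3-ylmethylmagnesium chloride 4 (not isolated)
Conditions: Mg turnings, THF, 0 °C; then 3, Li2CuCl4 (3 mol%), THF, 0 °C
Reagents that add atoms: none
Why: Copper-catalysed Grignard–allylic halide cross-coupling (Kochi–Schlosser type) should join the CH2 carbon of the furylmethyl reagent to the primary allylic carbon by SN2 displacement without allylic transposition, so the (E)-alkene of geranyl chloride is kept.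

**Step 3**
Reactants: 5 dendrolasin
Product: 6 (2E,6E)-9-(furan-3-yl)-2,6-dimethylnona-2,6-dien-1-ol
Conditions: SeO2 (0.2 equiv), t-BuOOH (2 equiv, in decane), salicylic acid (0.1 equiv), CH2Cl2, 0 °C to rt, stopped at partial conversion
Reagents that add atoms: selenium dioxide, O=[Se]=O (oxygen donor, turned over by tert-butyl hydroperoxide, CC(C)(C)OO)
Why: Riley allylic oxidation (ene reaction then [2,3]-shift) should attack the terminal, most accessible trisubstituted alkene and there only the (E)-methyl group, which fixes the (2E) geometry of the new allylic alcohol.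

**Step 4**
Reactants: 6 (2E,6E)-9-(furan-3-yl)-2,6-dimethylnona-2,6-dien-1-ol
Product: 7 3-[(3E,7E)-9-bromo-4,8-dimethylnona-3,7-dien-1-yl]furan
Conditions: CBr4 (1.2 equiv), PPh3 (1.25 equiv), CH2Cl2, 0 °C
Reagents that add atoms: carbon tetrabromide, BrC(Br)(Br)Br
Why: The Appel reaction converts a primary allylic alcohol into the bromide under neutral conditions by SN2 at the CH2 carbon, so neither the alkene geometry nor the furan should be affected.

**Step 5**
Reactants: 7 3-[(3E,7E)-9-bromo-4,8-dimethylnona-3,7-dien-1-yl]furan; 8 2-(2-bromoethyl)-1,3-dioxolane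
Product: 10 2-[(4E,8E)-11-(furan-3-yl)-4,8-dimethylundeca-4,8-dien-1-yl]-1,3-dioxolane, via 2-(1,3-dioxolan-2-yl)ethylmagnesium bromide 9 (not isolated)
Conditions: 8, Mg turnings, THF, 25 °C; then 7, Li2CuCl4 (5 mol%), THF, –78 to 0 °C
Reagents that add atoms: none
Why: Copper-catalysed coupling of a primary alkyl Grignard reagent with a primary allylic bromide (Kochi–Schlosser type) should occur at the CH2Br carbon and keep the (E)-trisubstituted alkene, while the dioxolane carries the future aldehyde through the organometallic step.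

**Step 6**
Reactants: 10 2-[(4E,8E)-11-(furan-3-yl)-4,8-dimethylundeca-4,8-dien-1-yl]-1,3-dioxolane
Product: 11 (5E,9E)-12-(furan-3-yl)-5,9-dimethyldodeca-5,9-dienal
Conditions: pyridinium p-toluenesulfonate (0.3 equiv), acetone/H2O (10:1), 55 °C
Reagents that add atoms: water, O
Why: Acid-catalysed acetal hydrolysis under buffered pyridinium conditions should free the aldehyde while the 3-alkylfuran and the trisubstituted alkenes tolerate the weak acid.

**Step 7**
Reactants: 11 (5E,9E)-12-(furan-3-yl)-5,9-dimethyldodeca-5,9-dienal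
Product: 12 S-ethyl (2E,7E,11E)-14-(furan-3-yl)-7,11-dimethyltetradeca-2,7,11-trienethioate
Conditions: Ph3P=CHC(O)SEt (1.3 equiv), CH2Cl2, 40 °C
Reagents that add atoms: S-ethyl 2-(triphenyl-λ5-phosphanylidene)ethanethioate, CCSC(=O)C=P(c1ccccc1)(c1ccccc1)c1ccccc1
Why: A Wittig reaction with a stabilised ylide on an unbranched aldehyde should give the (E)-enethioate, the acceptor best suited to the next step.

**Step 8**
Reactants: 12 S-ethyl (2E,7E,11E)-14-(furan-3-yl)-7,11-dimethyltetradeca-2,7,11-trienethioate
Product: 14 S-ethyl (3S,7E,11E)-14-(furan-3-yl)-3,7,11-trimethyltetradeca-7,11-dienethioate, via bromomagnesium thioester enolate 13 (not isolated)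
Conditions: MeMgBr (1.3 equiv), CuBr·SMe2 (3 mol%), (S)-1-[(RP)-2-(diphenylphosphino)ferrocenyl]ethyldicyclohexylphosphine (Josiphos, 3.6 mol%), t-BuOMe, –75 °C; aqueous work-up
Reagents that add atoms: methylmagnesium bromide, C[Mg]Br
Why: Copper-catalysed enantioselective conjugate addition of a Grignard reagent to an (E)-enethioate should set the (S)-centre, the chiral ferrocenyl diphosphine–copper complex delivering methyl to the Si face of C3; the isolated alkenes and the furan are not acceptors.

**Step 9**
Reactants: 14 S-ethyl (3S,7E,11E)-14-(furan-3-yl)-3,7,11-trimethyltetradeca-7,11-dienethioate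
Product: 15 (3S,7E,11E)-14-(furan-3-yl)-N-methoxy-N,3,7,11-tetramethyltetradeca-7,11-dienamide
Conditions: MeNH(OMe)·HCl (2 equiv), i-PrMgCl (4 equiv), THF, –20 to 0 °C; aqueous work-up
Reagents that add atoms: N,O-dimethylhydroxylamine hydrochloride, CNOC.Cl
Why: Aminolysis of the activated thioester by the magnesium amide of N,O-dimethylhydroxylamine gives the Weinreb amide, and the stereocentre, β to the carbonyl, cannot epimerise.

**Step 10**
Reactants: 15 (3S,7E,11E)-14-(furan-3-yl)-N-methoxy-N,3,7,11-tetramethyltetradeca-7,11-dienamide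
Product: 17 (5S,9E,13E)-16-(furan-3-yl)-5,9,13-trimethylhexadeca-1,9,13-trien-3-one, via magnesium-chelated tetrahedral adduct 16 (not isolated)
Conditions: CH2=CHMgBr (1.5 equiv), THF, 0 °C; inverse quench into cold 1 M aq. HCl
Reagents that add atoms: vinylmagnesium bromide, C=C[Mg]Br
Why: In the Weinreb ketone synthesis the chelated adduct prevents a second addition, and the acidic inverse quench protonates the liberated amine before it can add to the new enone.

**Step 11**
Reactants: 17 (5S,9E,13E)-16-(furan-3-yl)-5,9,13-trimethylhexadeca-1,9,13-trien-3-one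
Product: 19 (3Z,5S,9E,13E)-16-(furan-3-yl)-5,9,13-trimethylhexadeca-1,3,9,13-tetraen-3-yl 2-methylprop-2-enoate, via lithium (Z)-dienolate 18 (not isolated)
Conditions: LiN(SiMe3)2 (1.1 equiv), THF, –78 °C, slow addition of 17; then methacrylic anhydride (1.3 equiv), –78 to –20 °C
Reagents that add atoms: methacrylic anhydride, C=C(C)C(=O)OC(=O)C(C)=C
Why: Kinetic α′-deprotonation of the enone (the CH2 next to the stereocentre is the only enolisable position) should give the cross-conjugated dienolate with oxygen cis to the alkyl chain, which avoids allylic strain with the vinyl group, and O-acylation by the hard anhydride then fixes this as the (Z)-enol ester.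

**Step 12**
Reactants: 19 (3Z,5S,9E,13E)-16-(furan-3-yl)-5,9,13-trimethylhexadeca-1,3,9,13-tetraen-3-yl 2-methylprop-2-enoate
Product: 20 (5Z)-5-[(2S,6E,10E)-13-(furan-3-yl)-2,6,10-trimethyltrideca-6,10-dien-1-ylidene]-3-methylfuran-2(5H)-one
Conditions: second-generation Grubbs catalyst [RuCl2(H2IMes)(PCy3)(=CHPh)] (10 mol%, two portions), 1,4-benzoquinone (20 mol%), toluene (2 mM), 80 °C, argon sparge
Reagents that add atoms: none
Why: Proposed new method: the ruthenium alkylidene should load on the only monosubstituted alkene (the vinyl group on C5) to give an acyloxy-substituted vinylcarbene, which adds in [2+2] fashion to the 1,1-disubstituted methacrylate alkene; cycloreversion of the ruthenacyclobutane releases the C3=C4 bond and Ru=CH2, which leaves as ethene. The closest known reaction types are the ring-closing metathesis of allyl methacrylates to α-methylbutenolides and ene–diene metathesis through vinylalkylidenes; what is new is that the alcohol part is a (Z)-dienol, so the exocyclic alkene is in place before closure. The five-membered lactone is closed by ring-closing olefin metathesis between two alkene termini, formally a 5-exo attack of the carbene on the acrylate followed by cycloreversion. No stereocentre is formed: the (Z) geometry of the exocyclic alkene comes unchanged from the enol ester and the (S)-centre is a spectator. The step needs site selectivity among five C=C bonds and the furan; it is secured because only one alkene is monosubstituted, closure onto the methacrylate is the only low-strain cyclisation (the chain alkenes would give eight- or nine-membered rings and the enol-ester alkene is trisubstituted and oxygen-substituted), and high dilution with benzoquinone should suppress dimerisation and alkene migration.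

**Compound list**

1 | furan-3-ylmethanol | OCc1ccoc1 | starting material
2 | 3-(chloromethyl)furan | ClCc1ccoc1 | intermediate
3 | geranyl chloride, (2E)-1-chloro-3,7-dimethylocta-2,6-diene | CC(C)=CCC/C(C)=C/CCl | starting material
4 | furan-3-ylmethylmagnesium chloride | Cl[Mg]Cc1ccoc1 | intermediate (not isolated)
5 | dendrolasin, 3-[(3E)-4,8-dimethylnona-3,7-dien-1-yl]furan | CC(C)=CCC/C(C)=C/CCc1ccoc1 | intermediate
6 | (2E,6E)-9-(furan-3-yl)-2,6-dimethylnona-2,6-dien-1-ol | OC/C(C)=C/CC/C(C)=C/CCc1ccoc1 | intermediate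
7 | 3-[(3E,7E)-9-bromo-4,8-dimethylnona-3,7-dien-1-yl]furan | BrC/C(C)=C/CC/C(C)=C/CCc1ccoc1 | intermediate
8 | 2-(2-bromoethyl)-1,3-dioxolane | BrCCC1OCCO1 | starting material
9 | [2-(1,3-dioxolan-2-yl)ethyl]magnesium bromide | Br[Mg]CCC1OCCO1 | intermediate (not isolated)
10 | 2-[(4E,8E)-11-(furan-3-yl)-4,8-dimethylundeca-4,8-dien-1-yl]-1,3-dioxolane | O1CCOC1CCC/C(C)=C/CC/C(C)=C/CCc1ccoc1 | intermediate
11 | (5E,9E)-12-(furan-3-yl)-5,9-dimethyldodeca-5,9-dienal | O=CCCC/C(C)=C/CC/C(C)=C/CCc1ccoc1 | intermediate
12 | S-ethyl (2E,7E,11E)-14-(furan-3-yl)-7,11-dimethyltetradeca-2,7,11-trienethioate | CCSC(=O)/C=C/CCC/C(C)=C/CC/C(C)=C/CCc1ccoc1 | intermediate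
13 | bromomagnesium (3S,7E,11E)-1-(ethylsulfanyl)-14-(furan-3-yl)-3,7,11-trimethyltetradeca-1,7,11-trien-1-olate (enolate geometry not defined) | CCSC(O[Mg]Br)=C[C@@H](C)CCC/C(C)=C/CC/C(C)=C/CCc1ccoc1 | intermediate (not isolated)
14 | S-ethyl (3S,7E,11E)-14-(furan-3-yl)-3,7,11-trimethyltetradeca-7,11-dienethioate | CCSC(=O)C[C@@H](C)CCC/C(C)=C/CC/C(C)=C/CCc1ccoc1 | intermediate
15 | (3S,7E,11E)-14-(furan-3-yl)-N-methoxy-N,3,7,11-tetramethyltetradeca-7,11-dienamide | CON(C)C(=O)C[C@@H](C)CCC/C(C)=C/CC/C(C)=C/CCc1ccoc1 | intermediate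
16 | bromomagnesium (5S,9E,13E)-16-(furan-3-yl)-3-[methoxy(methyl)amino]-5,9,13-trimethylhexadeca-1,9,13-trien-3-olate | C=CC(O[Mg]Br)(N(C)OC)C[C@@H](C)CCC/C(C)=C/CC/C(C)=C/CCc1ccoc1 | intermediate (not isolated)
17 | (5S,9E,13E)-16-(furan-3-yl)-5,9,13-trimethylhexadeca-1,9,13-trien-3-one | C=CC(=O)C[C@@H](C)CCC/C(C)=C/CC/C(C)=C/CCc1ccoc1 | intermediate
18 | lithium (3Z,5S,9E,13E)-16-(furan-3-yl)-5,9,13-trimethylhexadeca-1,3,9,13-tetraen-3-olate | C=C/C(=C/[C@@H](C)CCC/C(C)=C/CC/C(C)=C/CCc1ccoc1)O[Li] | intermediate (not isolated)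
19 | (3Z,5S,9E,13E)-16-(furan-3-yl)-5,9,13-trimethylhexadeca-1,3,9,13-tetraen-3-yl 2-methylprop-2-enoate | C=C/C(=C/[C@@H](C)CCC/C(C)=C/CC/C(C)=C/CCc1ccoc1)OC(=O)C(C)=C | intermediate
20 | (5Z)-5-[(2S,6E,10E)-13-(furan-3-yl)-2,6,10-trimethyltrideca-6,10-dien-1-ylidene]-3-methylfuran-2(5H)-one | CC1=C/C(=C/[C@@H](C)CCC/C(C)=C/CC/C(C)=C/CCc2ccoc2)OC1=O | target

**Step count and risks**

Total steps: 12. Longest linear sequence: 12 steps (from 1; 3 and 8 are purchased).

Steps most likely to fail:

1. Step 12 (Proposed new method). The carbene formed on the diene terminus may rest as an unreactive chelated or η3-vinylcarbene species, or the diene may oligomerise, so that the ring does not close. The fallback uses known chemistry, sets out from vinyl ketone 17 and returns at 20. Luche reduction (NaBH4, CeCl3·7H2O, MeOH, –40 °C) should give allylic alcohol F1 as a mixture of carbinol epimers, which is of no consequence. Esterification with methacryloyl chloride, Et3N and DMAP gives methacrylate F2. Ring-closing metathesis of this allyl methacrylate (second-generation Grubbs catalyst, CH2Cl2, reflux) gives 5-alkylbutenolide F3. Silylation (i-Pr3SiOTf, Et3N, CH2Cl2, 0 °C) gives 2-silyloxyfuran F4, and selenenylation at C5 (PhSeCl, –78 °C) gives selenide F5. Oxidation (H2O2, pyridine, 0 °C) gives selenoxide F6, whose syn-elimination can use only the exocyclic CH2 hydrogens and should deliver 20. A trace of I2 would equilibrate any (E)-isomer to the more stable (Z)-isomer.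

2. Step 11. Anionic polymerisation or amide addition at the vinyl ketone, C-acylation, or formation of an (E)/(Z) mixture of dienolates may occur. The fallback sets out from 17 and returns at 19. Soft enolisation (Me3SiOTf, Et3N, CH2Cl2, 0 °C), which avoids a strong base and equilibrates to the (Z)-isomer, should give silyl dienol ether F7. Fluoride-catalysed acyl transfer with methacryloyl fluoride (catalytic tetrabutylammonium difluorotriphenylsilicate, THF, 0 °C) then gives 19.

3. Step 3. Oxidative degradation of the furan, competing oxidation at the internal alkene, or over-oxidation to the enal may occur. The fallback oxidises before the furan is present; it sets out from chloride 2 (as its Grignard reagent 4) and returns at 6. Commercial geranyl acetate, in which the acetate deactivates the 2,3-alkene, is oxidised (catalytic SeO2, t-BuOOH, CH2Cl2) to hydroxy acetate F8. Silylation (t-BuMe2SiCl, imidazole, DMF) gives silyl ether F9. Coupling with 4 (Li2CuCl4, THF, –20 °C, the allylic acetate serving as leaving group) gives silyl ether F10, and Bu4NF in THF then gives 6.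

**Further compounds**

F1 | step 12 | (5S,9E,13E)-16-(furan-3-yl)-5,9,13-trimethylhexadeca-1,9,13-trien-3-ol (both C3 epimers) | C=CC(O)C[C@@H](C)CCC/C(C)=C/CC/C(C)=C/CCc1ccoc1
F2 | step 12 | (5S,9E,13E)-16-(furan-3-yl)-5,9,13-trimethylhexadeca-1,9,13-trien-3-yl 2-methylprop-2-enoate (both C3 epimers) | C=CC(OC(=O)C(C)=C)C[C@@H](C)CCC/C(C)=C/CC/C(C)=C/CCc1ccoc1
F3 | step 12 | 5-[(2S,6E,10E)-13-(furan-3-yl)-2,6,10-trimethyltrideca-6,10-dien-1-yl]-3-methylfuran-2(5H)-one (both C5 epimers) | CC1=CC(C[C@@H](C)CCC/C(C)=C/CC/C(C)=C/CCc2ccoc2)OC1=O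
F4 | step 12 | {[5-((2S,6E,10E)-13-(furan-3-yl)-2,6,10-trimethyltrideca-6,10-dien-1-yl)-3-methylfuran-2-yl]oxy}tri(propan-2-yl)silane | Cc1cc(C[C@@H](C)CCC/C(C)=C/CC/C(C)=C/CCc2ccoc2)oc1O[Si](C(C)C)(C(C)C)C(C)C
F5 | step 12 | 5-[(2S,6E,10E)-13-(furan-3-yl)-2,6,10-trimethyltrideca-6,10-dien-1-yl]-3-methyl-5-(phenylselanyl)furan-2(5H)-one | CC1=CC(C[C@@H](C)CCC/C(C)=C/CC/C(C)=C/CCc2ccoc2)([Se]c2ccccc2)OC1=O
F6 | step 12 | 5-(benzeneseleninyl)-5-[(2S,6E,10E)-13-(furan-3-yl)-2,6,10-trimethyltrideca-6,10-dien-1-yl]-3-methylfuran-2(5H)-one | CC1=CC(C[C@@H](C)CCC/C(C)=C/CC/C(C)=C/CCc2ccoc2)([Se](=O)c2ccccc2)OC1=O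
F7 | step 11 | {[(3Z,5S,9E,13E)-16-(furan-3-yl)-5,9,13-trimethylhexadeca-1,3,9,13-tetraen-3-yl]oxy}trimethylsilane | C=C/C(=C/[C@@H](C)CCC/C(C)=C/CC/C(C)=C/CCc1ccoc1)O[Si](C)(C)C
F8 | step 3 | (2E,6E)-8-hydroxy-3,7-dimethylocta-2,6-dien-1-yl acetate | CC(=O)OC/C=C(\C)CC/C=C(\C)CO
F9 | step 3 | (2E,6E)-8-[(tert-butyldimethylsilyl)oxy]-3,7-dimethylocta-2,6-dien-1-yl acetate | CC(=O)OC/C=C(\C)CC/C=C(\C)CO[Si](C)(C)C(C)(C)C
F10 | step 3 | tert-butyl{[(2E,6E)-9-(furan-3-yl)-2,6-dimethylnona-2,6-dien-1-yl]oxy}dimethylsilane | CC(C)(C)[Si](C)(C)OC/C(C)=C/CC/C(C)=C/CCc1ccoc1
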